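I read the grey, red and teal flasks at 20 s and the ochre tank at steady state after a mean stay of 20 s, wanting the complex with two exchanged at that moment.

    leaving ligand + incoming ligand ⇌ idle adduct, settled at all times (K1 = 10 M⁻¹)
    scavenger + leaving ligand → scavenged by-product (k2 = 3.1 M⁻¹ s⁻¹)
    incoming ligand → decomposed reagent (k3 = 0.016 s⁻¹)
    starting complex + incoming ligand → leaving ligand + complex with one exchanged (k4 = 27 M⁻¹ s⁻¹)
    complex with two exchanged + incoming ligand ⇌ leaving ligand + complex with three exchanged (K5 = 23, k5 = 37 M⁻¹ s⁻¹)
    complex with one exchanged + incoming ligand → leaving ligand + complex with two exchanged (k6 = 84 M⁻¹ s⁻¹)

all flasks: scavenger 1.20 equiv
- ochre: starting complex 0.054 M; incoming ligand 1.20 equiv; a single well-mixed tank run continuously and read at steady state, 20 s in it on average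
- red: starting complex 0.054 M; incoming ligand 1.20 equiv (fed, over 10.0 s); all but incoming ligand at the start; incoming ligand goes in evenly over 10.0 s, the run ends at 20 s; time 20 s
- teal: starting complex 0.054 M (fed, over 10.0 s); incoming ligand 1.20 equiv; a stirred flask in which starting complex is dosed at a steady rate over 10.0 s without added volume, worked up at 20 s; time 20 s
- grey: starting complex 0.054 M; incoming ligand 1.20 equiv; everything together in a closed stirred flask, run for 20 s; time 20 s

- the set-up with the highest amount of complex with two exchanged at the outlet or at the end, in percent of the starting complex put in ("none" if the first two lie within 2 percentage points) (ochre / red / teal / grey / none)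
- amount of complex with two exchanged at the outlet or at the end, in percent of the starting complex put in, ochre
- amount of complex with two exchanged at the outlet or at the end, in percent of the starting complex put in, red
- amount of complex with two exchanged at the outlet or at the end, in percent of the starting complex put in, teal
- amount of complex with two exchanged at the outlet or at the end, in percent of the starting complex put in, grey

- what is said of leaving ligand includes idle adduct
- the stated concentrations are those of everything mixed, before any reaction; amounts are the same in each set-up
- the feed brings no volume worth counting
- run time (red): 20 s

Each exchange takes one incoming ligand, and I judged the decomposition a small drain on it in grey, because its half-life of 43 s is far longer than the 0.40 s of the starting complex by step 4 alone at the charged concentrations. So I froze the exchange budget n, the exchanges the charge pays for per starting complex, at 1.20. Two exchanges per complex gave a first ceiling of 60.0% for the complex with two exchanged.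

For a floor I took grey and dropped the back step, which gives complex with two exchanged back and whose constant of 1.61 M⁻¹ s⁻¹ is far below 27 M⁻¹ s⁻¹. The forward exchanges share one ligand concentration, so their shares depend on the rate constants and on a clock τ, the time integral of that concentration. At τ equal to the reciprocal of 37 M⁻¹ s⁻¹, the chain held 23.0% of the complex with two exchanged and 17.9% of the complex with one exchanged, having spent 0.965 exchanges. At the reciprocal of 27 M⁻¹ s⁻¹, it held 27.6% of the complex with two exchanged and 15.3% of the complex with one exchanged, having spent 1.31. The budget lies between those two spendings, so the floor lay between those two holdings. Freezing the complex with one exchanged at that last share and supposing every complex with three exchanged returned tightened the ceiling, as an estimate for grey, to 52.3%.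

The forecast gave grey 37%, red 34%, teal 23% and ochre 22%, naming grey best, since “leaving ligand that lingers then pushes the three-exchanged complex back to it”. Its grey figure stands above my floor and below my ceiling.

The simulation gave grey 36.4%, red 33.3%, teal 23.0% and ochre 21.9%, so grey leads. In grey, incoming ligand, the limiting reagent, stood at 0.092% of its charge, and the complexes held 1.19 exchanges against the budget of 1.20. A neighbouring teal flask was charged with 3.00 equiv of incoming ligand. Its budget, less the decomposed reagent, came to 2.76 exchanges, of which its complexes held 2.58 while incoming ligand still free or in the idle adduct stood for 0.177, with the complex with three exchanged at 62.9% and the complex with two exchanged at 34.3%.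

The rate constants stand for no real mixture.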